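C1(Me)=C2–C3(ring B of the flavonol)–C4(2,4-dihydroxybenzoyl, ring D)–C5(2,4-dihydroxyphenyl, ring E)–C6H2 numbers the cyclohexene throughout; rings A and C are the chromone.
Retrosynthesis: the eight OH groups are masked as MOM ethers; then C3–C4 is cut and C4 is re-bonded to C1 (retro 1,3-shift). This contracts the cyclohexene to the cyclobutane C1–C4–C5–C6, with methyl and an (E)-styryl arm (C2=C3–ring B) on C1.
Enabling feature: C3 is allylic to C1=C2 and benzylic to ring B (two ortho oxygens), and C4 is the α-carbon of an aryl ketone with a chelating ortho oxygen. In the four-membered isomer this donor/acceptor pair flanks the strained C1–C4 bond, which can ionize and re-close at C3.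
Further cuts: C3–ring B (Heck), C5–ring E (rhodium 1,4-arylation), C4–CO–ring D (carbonylative Suzuki–Miyaura), back to 2-methyl-2-vinylcyclobutanone from cyclopropyl phenyl sulfide and methyl vinyl ketone. The iodoflavonol comes from 2-iodoresorcinol and resacetophenone.
Forward ring order: cyclopropane → cyclobutanone → cyclobutene → cyclobutane → cyclohexene; pyranone ring C is closed separately (Algar–Flynn–Oyamada) and joined by the Heck reaction.
Stereochemistry: C5 is set by a chiral diene–rhodium catalyst; quaternary C1 is carried as both epimers and erased; C3 and C4 are set from C5 in the ring expansion (all groups equatorial).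

Key step: step 15

Assumption: the target is taken as the all-trans (3R,4R,5S) isomer encoded in the SMILES. The sense of induction of the rhodium–diene catalyst in step 7 is assigned by analogy only, and the mirror-image ligand would be used if the opposite sense were found.

Step 1
Reactants: 1 4-bromoresorcinol
Product: 2 1-bromo-2,4-bis(methoxymethoxy)benzene
Conditions: NaH, MOMCl, DMF, 0 °C to rt
Reagents that add atoms: chloromethyl methyl ether, COCCl
Why: Williamson-type O-alkylation of both phenoxides gives the MOM acetals, which withstand the organolithium, palladium, rhodium and base steps ahead and leave together under mild acid at the end.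

Step 2
Reactants: 2 1-bromo-2,4-bis(methoxymethoxy)benzene
Product: 5 [2,4-bis(methoxymethoxy)phenyl]boronic acid, via aryllithium 3 (not isolated), via lithium aryltriisopropoxyborate 4 (not isolated)
Conditions: n-BuLi, THF, −78 °C; B(Oi-Pr)3, −78 °C to rt; then H2O
Reagents that add atoms: triisopropyl borate, CC(C)OB(OC(C)C)OC(C)C; water, O
Why: Bromine–lithium exchange, assisted by the ortho MOM oxygen, followed by electrophilic borylation and hydrolysis is the standard route to an arylboronic acid, and this one serves twice, as ring D and as ring E.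

Step 3
Reactants: 6 cyclopropyl phenyl sulfide; 7 but-3-en-2-one (methyl vinyl ketone)
Product: 9 2-[1-(phenylsulfanyl)cyclopropyl]but-3-en-2-ol (racemic), via 1-lithio-1-(phenylsulfanyl)cyclopropane 8 (not isolated)
Conditions: n-BuLi, THF, 0 °C; then 7, −78 °C; then H2O
Reagents that add atoms: none
Why: Sulfur-assisted α-lithiation of the cyclopropane and 1,2-addition of the hard organolithium to the enone carbonyl at low temperature give the tertiary allylic carbinol, whose stereocentre is of no consequence.

Step 4
Reactants: 9 2-[1-(phenylsulfanyl)cyclopropyl]but-3-en-2-ol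
Product: 10 2-ethenyl-2-methylcyclobutan-1-one (racemic)
Conditions: TsOH·H2O (cat.), wet toluene, 80 °C
Reagents that add atoms: water, O
Why: Acid-induced cyclopropylcarbinyl-to-cyclobutyl ring enlargement (semipinacol type) is driven by the sulfur-stabilized cyclobutyl cation, whose hydrolysis gives the ketone and places methyl and vinyl on the future C1, racemic but harmless because C1 becomes sp2 in step 15.

Step 5
Reactants: 10 2-ethenyl-2-methylcyclobutan-1-one
Product: 12 4-ethenyl-4-methylcyclobut-1-en-1-yl trifluoromethanesulfonate (racemic), via potassium enolate 11 (not isolated)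
Conditions: KN(SiMe3)2, THF, −78 °C; PhNTf2, −78 to 0 °C
Reagents that add atoms: N-phenylbis(trifluoromethanesulfonimide), O=S(=O)(N(c1ccccc1)S(=O)(=O)C(F)(F)F)C(F)(F)F
Why: Enolization can only go toward C5 because C1 is quaternary, and O-sulfonylation of the enolate (enol triflate formation) fixes the C4=C5 double bond and makes C4 a coupling site.

Step 6
Reactants: 12 4-ethenyl-4-methylcyclobut-1-en-1-yl trifluoromethanesulfonate; 5 [2,4-bis(methoxymethoxy)phenyl]boronic acid
Product: 13 [2,4-bis(methoxymethoxy)phenyl](4-ethenyl-4-methylcyclobut-1-en-1-yl)methanone (racemic)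
Conditions: PdCl2(dppf) (5 mol %), CO (1 atm), K2CO3, anisole, 60 °C
Reagents that add atoms: carbon monoxide, [C-]#[O+]
Why: Carbonylative Suzuki–Miyaura coupling of an alkenyl triflate should work because CO insertion into the alkenylpalladium bond outruns transmetalation of the hindered ortho-substituted boronic acid, and it installs the aroyl group on C4 in one operation.

Step 7
Reactants: 13 [2,4-bis(methoxymethoxy)phenyl](4-ethenyl-4-methylcyclobut-1-en-1-yl)methanone; 5 [2,4-bis(methoxymethoxy)phenyl]boronic acid
Product: 14 [(1R,4S)-4-[2,4-bis(methoxymethoxy)phenyl]-2-ethenyl-2-methylcyclobutyl][2,4-bis(methoxymethoxy)phenyl]methanone (both epimers at the quaternary carbon)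
Conditions: [RhCl(C2H4)2]2 (3 mol %), (1R,4R)-2,5-diphenylbicyclo[2.2.2]octa-2,5-diene (6.6 mol %), KOH (aq, 0.5 equiv), dioxane, 30 °C
Reagents that add atoms: none
Why: Hayashi–Miyaura 1,4-addition, with close precedent in the arylation of cyclobutene-1-carboxylates, delivers ring E to the unhindered β-carbon C5 of the strained enone on the face chosen by the chiral diene, the methyl and vinyl groups on the remote C1 being too alike in size to override the catalyst in either enantiomer of 13, and protonation of the oxa-π-allylrhodium under basic conditions leaves the aroyl group trans to ring E.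

Step 8
Reactants: 15 2-iodoresorcinol
Product: 17 2,4-dihydroxy-3-iodobenzaldehyde, via aryl iminium chloride 16 (not isolated)
Conditions: POCl3, DMF, MeCN, −15 °C to rt; then H2O, 50 °C
Reagents that add atoms: N,N-dimethylformamide, CN(C)C=O; water, O
Why: Vilsmeier–Haack formylation can only strike the two equivalent positions that are ortho to one and para to the other hydroxyl group, so the 3-iodo-2,4-dihydroxy pattern of ring B follows without regiochemical doubt.

Step 9
Reactants: 17 2,4-dihydroxy-3-iodobenzaldehyde
Product: 18 3-iodo-2,4-bis(methoxymethoxy)benzaldehyde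
Conditions: NaH, MOMCl, DMF, 0 °C
Reagents that add atoms: chloromethyl methyl ether, COCCl
Why: Williamson-type O-alkylation under strong-base conditions also captures the hydrogen-bonded ortho hydroxyl group and shields both ring B oxygens.

Step 10
Reactants: 19 2,4-dihydroxyacetophenone
Product: 20 1-[2-hydroxy-4-(methoxymethoxy)phenyl]ethan-1-one
Conditions: MOMCl (1.1 equiv), K2CO3, acetone, rt
Reagents that add atoms: chloromethyl methyl ether, COCCl
Why: With a weak base only the 4-hydroxyl group is alkylated (selective Williamson-type protection) because the 2-hydroxyl group is locked in a hydrogen bond to the ketone, and it is needed free for ring closure in step 12.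

Step 11
Reactants: 18 3-iodo-2,4-bis(methoxymethoxy)benzaldehyde; 20 1-[2-hydroxy-4-(methoxymethoxy)phenyl]ethan-1-one
Product: 21 (E)-1-[2-hydroxy-4-(methoxymethoxy)phenyl]-3-[3-iodo-2,4-bis(methoxymethoxy)phenyl]prop-2-en-1-one
Conditions: KOH, EtOH, rt
Reagents that add atoms: none
Why: Claisen–Schmidt condensation of the methyl ketone with the non-enolizable aldehyde gives the (E)-chalcone by aldol addition and E1cB dehydration.

Step 12
Reactants: 21 (E)-1-[2-hydroxy-4-(methoxymethoxy)phenyl]-3-[3-iodo-2,4-bis(methoxymethoxy)phenyl]prop-2-en-1-one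
Product: 23 3-hydroxy-2-[3-iodo-2,4-bis(methoxymethoxy)phenyl]-7-(methoxymethoxy)-4H-chromen-4-one, via dihydroflavonol 22 (not isolated)
Conditions: H2O2 (30 % aq), NaOH, MeOH, 0 °C to rt
Reagents that add atoms: hydrogen peroxide, OO
Why: Algar–Flynn–Oyamada reaction, in which alkaline peroxide epoxidizes the enone, the phenoxide opens the epoxide in the 6-endo sense to the dihydroflavonol and further oxidation gives the flavonol, aurone formation being unlikely because ring A carries no second substituent next to the carbonyl group.

Step 13
Reactants: 23 3-hydroxy-2-[3-iodo-2,4-bis(methoxymethoxy)phenyl]-7-(methoxymethoxy)-4H-chromen-4-one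
Product: 24 2-[3-iodo-2,4-bis(methoxymethoxy)phenyl]-3,7-bis(methoxymethoxy)-4H-chromen-4-one
Conditions: MOMCl, K2CO3, acetone, reflux
Reagents that add atoms: chloromethyl methyl ether, COCCl
Why: Williamson-type O-alkylation of the acidic 3-hydroxyl group removes the last free OH so that no hydroxyl group can intercept palladium or the allyl cation later.

Step 14
Reactants: 14 [(1R,4S)-4-[2,4-bis(methoxymethoxy)phenyl]-2-ethenyl-2-methylcyclobutyl][2,4-bis(methoxymethoxy)phenyl]methanone; 24 2-[3-iodo-2,4-bis(methoxymethoxy)phenyl]-3,7-bis(methoxymethoxy)-4H-chromen-4-one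
Product: 25 2-[3-[(E)-2-[(2R,3S)-2-[2,4-bis(methoxymethoxy)benzoyl]-3-[2,4-bis(methoxymethoxy)phenyl]-1-methylcyclobutyl]ethenyl]-2,4-bis(methoxymethoxy)phenyl]-3,7-bis(methoxymethoxy)-4H-chromen-4-one (both epimers at the quaternary carbon)
Conditions: Pd(OAc)2 (10 mol %), (n-Bu)4NCl, NaHCO3, DMF, 60 °C
Reagents that add atoms: none
Why: Mizoroki–Heck reaction under ligand-free phase-transfer conditions, in which syn insertion places ring B on the terminal carbon C3 and syn β-hydride elimination gives the (E)-alkene, which cannot migrate because C1 bears no hydrogen, with close precedent in couplings of 2-iodoresorcinol diethers with 2-methylbut-3-en-2-ol.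

Step 15
Reactants: 25 2-[3-[(E)-2-[(2R,3S)-2-[2,4-bis(methoxymethoxy)benzoyl]-3-[2,4-bis(methoxymethoxy)phenyl]-1-methylcyclobutyl]ethenyl]-2,4-bis(methoxymethoxy)phenyl]-3,7-bis(methoxymethoxy)-4H-chromen-4-one
Product: 27 2-[3-[(1R,5S,6R)-6-[2,4-bis(methoxymethoxy)benzoyl]-5-[2,4-bis(methoxymethoxy)phenyl]-3-methylcyclohex-2-en-1-yl]-2,4-bis(methoxymethoxy)phenyl]-3,7-bis(methoxymethoxy)-4H-chromen-4-one, via ring-opened zwitterion 26 (not isolated)
Conditions: Sc(OTf)3 (1.2 equiv, one equivalent being expected to rest on the chromone), 2,6-di-tert-butylpyridine (0.3 equiv), 4 Å MS, CH2Cl2, −40 to 0 °C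
Reagents that add atoms: none
Why: Proposed new method: trivalent scandium held between the ketone oxygen and the ortho methoxymethoxy group of ring D makes C4 the acceptor end, and the methyl- and styryl-substituted C1 the donor end, of the strained C1–C4 bond, which should ionize to the scandium enolate/1-aryl-3-methylallyl cation 26 common to both C1 epimers, after which C4 recombines with the far allyl terminus C3, a formal 1,3-shift that enlarges the ring C1–C4–C5–C6 by C2 and C3. The closest known reaction types are the zwitterionic vinylcyclobutane-to-cyclohexene rearrangement of tetracyanoethylene–diene [2+2] adducts and the Sc(OTf)3-catalysed opening of donor–acceptor cyclobutanes to 1,4-dipoles. The six-membered ring closes in the 6-(enolexo)-endo-trig mode; the 4-exo return to C1 and O-closure at C1 to a dihydropyran are reversible under the same acid, so the unstrained cyclohexene is the sink. C5 is not touched and controls both new centres: because C5–C6 is already a full bond the closure passes through a sofa-like array in which ring E sits equatorial, allylic 1,3-strain turns the bulky chelated enolate carbon outward so that C4 becomes trans to C5, and ring B, which keeps the outside position of the (E)-styryl arm, ends pseudo-equatorial on C3, trans to the aroyl group and cis to ring E; C4 could in addition be equilibrated to this all-equatorial isomer. The step needs cleavage of C1–C4 and not of the likewise benzylic C4–C5 bond (which would scramble C5), and collapse of 26 rather than Grob-type fragmentation to enone plus diene; the first is secured by the tertiary and doubly conjugated allyl cation against a merely secondary benzyl cation and by strain relief at the quaternary carbon, the second by the intramolecular ion pair at low temperature in a non-nucleophilic solvent, with the hindered pyridine keeping adventitious acid from the MOM groups.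

Step 16
Reactants: 27 2-[3-[(1R,5S,6R)-6-[2,4-bis(methoxymethoxy)benzoyl]-5-[2,4-bis(methoxymethoxy)phenyl]-3-methylcyclohex-2-en-1-yl]-2,4-bis(methoxymethoxy)phenyl]-3,7-bis(methoxymethoxy)-4H-chromen-4-one
Product: 28 2-[3-[(1R,5S,6R)-6-(2,4-dihydroxybenzoyl)-5-(2,4-dihydroxyphenyl)-3-methylcyclohex-2-en-1-yl]-2,4-dihydroxyphenyl]-3,7-dihydroxy-4H-chromen-4-one (CNP0190989.1)
Conditions: HCl (3 M aq), MeOH–THF, 45 °C, argon
Reagents that add atoms: none
Why: Acid-catalysed transacetalization with methanol removes all eight MOM groups at once, and no stereocentre is endangered since the all-equatorial isomer is the thermodynamic one.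

Compound list
1 | 4-bromoresorcinol | Oc1ccc(Br)c(O)c1 | starting material
2 | 1-bromo-2,4-bis(methoxymethoxy)benzene | COCOc1ccc(Br)c(OCOC)c1 | intermediate
3 | [2,4-bis(methoxymethoxy)phenyl]lithium (not isolated) | [Li]c1ccc(OCOC)cc1OCOC | intermediate
4 | lithium [2,4-bis(methoxymethoxy)phenyl]triisopropoxyborate (not isolated) | [Li+].CC(C)O[B-](OC(C)C)(OC(C)C)c1ccc(OCOC)cc1OCOC | intermediate
5 | [2,4-bis(methoxymethoxy)phenyl]boronic acid | OB(O)c1ccc(OCOC)cc1OCOC | intermediate
6 | cyclopropyl phenyl sulfide | C1CC1Sc1ccccc1 | starting material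
7 | but-3-en-2-one | CC(=O)C=C | starting material
8 | 1-lithio-1-(phenylsulfanyl)cyclopropane (not isolated) | [Li]C1(CC1)Sc1ccccc1 | intermediate
9 | 2-[1-(phenylsulfanyl)cyclopropyl]but-3-en-2-ol, racemic | CC(O)(C=C)C1(CC1)Sc1ccccc1 | intermediate
10 | 2-ethenyl-2-methylcyclobutan-1-one, racemic | CC1(C=C)CCC1=O | intermediate
11 | potassium 4-ethenyl-4-methylcyclobut-1-en-1-olate (not isolated) | CC1(C=C)CC=C1[O-].[K+] | intermediate
12 | 4-ethenyl-4-methylcyclobut-1-en-1-yl trifluoromethanesulfonate, racemic | CC1(C=C)CC=C1OS(=O)(=O)C(F)(F)F | intermediate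
13 | [2,4-bis(methoxymethoxy)phenyl](4-ethenyl-4-methylcyclobut-1-en-1-yl)methanone, racemic | CC1(C=C)CC=C1C(=O)c1ccc(OCOC)cc1OCOC | intermediate
14 | vinylcyclobutane, (1R,4S), aroyl trans to aryl, both epimers at the quaternary carbon | CC1(C=C)[C@H](C(=O)c2ccc(OCOC)cc2OCOC)[C@@H](c2ccc(OCOC)cc2OCOC)C1 | intermediate
15 | 2-iodoresorcinol | Oc1cccc(O)c1I | starting material
16 | (2,4-dihydroxy-3-iodobenzylidene)dimethylammonium chloride (not isolated) | C[N+](C)=Cc1ccc(O)c(I)c1O.[Cl-] | intermediate
17 | 2,4-dihydroxy-3-iodobenzaldehyde | O=Cc1ccc(O)c(I)c1O | intermediate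
18 | 3-iodo-2,4-bis(methoxymethoxy)benzaldehyde | O=Cc1ccc(OCOC)c(I)c1OCOC | intermediate
19 | 2,4-dihydroxyacetophenone | CC(=O)c1ccc(O)cc1O | starting material
20 | 1-[2-hydroxy-4-(methoxymethoxy)phenyl]ethan-1-one | CC(=O)c1ccc(OCOC)cc1O | intermediate
21 | (E)-2'-hydroxychalcone with iodinated ring B | COCOc1ccc(C(=O)/C=C/c2ccc(OCOC)c(I)c2OCOC)c(O)c1 | intermediate
22 | 3-hydroxy-2-[3-iodo-2,4-bis(methoxymethoxy)phenyl]-7-(methoxymethoxy)chroman-4-one, racemic (not isolated) | COCOc1ccc2C(=O)C(O)C(Oc2c1)c1ccc(OCOC)c(I)c1OCOC | intermediate
23 | 3-hydroxy-2-[3-iodo-2,4-bis(methoxymethoxy)phenyl]-7-(methoxymethoxy)-4H-chromen-4-one | O=c1c(O)c(-c2ccc(OCOC)c(I)c2OCOC)oc2cc(OCOC)ccc12 | intermediate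
24 | 2-[3-iodo-2,4-bis(methoxymethoxy)phenyl]-3,7-bis(methoxymethoxy)-4H-chromen-4-one | O=c1c(OCOC)c(-c2ccc(OCOC)c(I)c2OCOC)oc2cc(OCOC)ccc12 | intermediate
25 | (E)-styrylcyclobutane, (2R,3S), both epimers at the quaternary carbon | CC1(/C=C/c2c(OCOC)ccc(-c3oc4cc(OCOC)ccc4c(=O)c3OCOC)c2OCOC)[C@H](C(=O)c2ccc(OCOC)cc2OCOC)[C@@H](c2ccc(OCOC)cc2OCOC)C1 | intermediate
26 | ring-opened enolate/allyl cation zwitterion, drawn without scandium (not isolated) | C/C(=C/[CH+]c1c(OCOC)ccc(-c2oc3cc(OCOC)ccc3c(=O)c2OCOC)c1OCOC)C[C@H](c1ccc(OCOC)cc1OCOC)C=C([O-])c1ccc(OCOC)cc1OCOC | intermediate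
27 | octa-MOM ether of the target, (1R,5S,6R), all-trans | CC1=C[C@@H](c2c(OCOC)ccc(-c3oc4cc(OCOC)ccc4c(=O)c3OCOC)c2OCOC)[C@H](C(=O)c2ccc(OCOC)cc2OCOC)[C@@H](c2ccc(OCOC)cc2OCOC)C1 | intermediate
28 | CNP0190989.1 | CC1=C[C@@H](c2c(O)ccc(-c3oc4cc(O)ccc4c(=O)c3O)c2O)[C@H](C(=O)c2ccc(O)cc2O)[C@@H](c2ccc(O)cc2O)C1 | target

Total step count: 16. Longest linear sequence: 8 steps (3–7, then 14–16). The iodoflavonol branch (8, 9, 11–13, then 14–16) is equally long.

Steps most likely to fail

1. Step 15 (labelled).
- The second benzylic bond C4–C5 may ionize in competition, which would erode the configuration at C5.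
- The zwitterion may fragment into enone and diene, which would then recombine bimolecularly and lose stereochemical information.
- Closure may take place on the wrong face of the allyl terminus.
- MOM groups may be lost, or the Lewis acid may be held up on the chromone.

The fallback sets out from 25 and returns at 27 by the classical thermal vinylcyclobutane-to-cyclohexene rearrangement, a promoter-free homolytic 1,3-shift. Compound 25 is heated in degassed o-xylene at about 130 °C in base-washed glass with a radical inhibitor. Homolysis of the same C1–C4 bond gives an α-acyl/aryl-conjugated allyl diradical that closes at C3 while C5 stays untouched. Neither the MOM groups nor the chromone can interfere. Enantiomeric purity would be checked, and upgraded by crystallization if cycloreversion intervenes. This fallback makes no compound outside the list (entry F0).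

2. Step 7. Carborhodation may be slow or unselective for the mismatched enantiomer of the racemic enone, and the electron-rich ortho-substituted boronic acid may protodeboronate. The fallback sets out from triflate 12 and moves the arylation to the ester class on which it is established.
- Methoxycarbonylation (Pd(OAc)2, dppp, CO, MeOH, Et3N) gives methyl 4-ethenyl-4-methylcyclobut-1-ene-1-carboxylate F1.
- The same rhodium–diene arylation with 5 gives methyl (1R,4S)-4-[2,4-bis(methoxymethoxy)phenyl]-2-ethenyl-2-methylcyclobutane-1-carboxylate F2.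
- i-PrMgCl with MeNH(OMe)·HCl gives the corresponding N-methoxy-N-methylamide F3.
- Aryllithium 3, made from 2, converts F3 into ketone 14, where the route is rejoined.

3. Step 14. Insertion may be sluggish between the doubly ortho-substituted arylpalladium species and the alkene next to a quaternary carbon, and the donor–acceptor cyclobutane is under thermal stress during a long reaction. The fallback sets out from 14 and forms the C3–ring B bond by cross-coupling instead of insertion.
- Cross-metathesis with vinylboronic acid pinacol ester (second-generation Hoveyda–Grubbs catalyst, CH2Cl2, 40 °C) gives the (E)-alkenylboronic acid pinacol ester F4.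
- Suzuki–Miyaura coupling with iodide 24 (Pd(OAc)2, SPhos, K3PO4, THF–H2O, 40 °C) returns to 25.

Further compounds
F0 | step 15 | none | none
F1 | step 7 | methyl 4-ethenyl-4-methylcyclobut-1-ene-1-carboxylate | CC1(C=C)CC=C1C(=O)OC
F2 | step 7 | methyl (1R,4S)-4-[2,4-bis(methoxymethoxy)phenyl]-2-ethenyl-2-methylcyclobutane-1-carboxylate | CC1(C=C)[C@H](C(=O)OC)[C@@H](c2ccc(OCOC)cc2OCOC)C1
F3 | step 7 | (1R,4S)-4-[2,4-bis(methoxymethoxy)phenyl]-2-ethenyl-N-methoxy-N,2-dimethylcyclobutane-1-carboxamide | CC1(C=C)[C@H](C(=O)N(C)OC)[C@@H](c2ccc(OCOC)cc2OCOC)C1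
F4 | step 14 | (E)-alkenylboronic acid pinacol ester of 14 | CC1(/C=C/B2OC(C)(C)C(C)(C)O2)[C@H](C(=O)c2ccc(OCOC)cc2OCOC)[C@@H](c2ccc(OCOC)cc2OCOC)C1
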